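The ten-membered carbocycle is closed last, across C7–C8 (C7 = ring-fusion CH beside the methylene carbon C11, C8 = CHOH), by an intramolecular Nozaki–Hiyama allylation. The step exploits the homoallylic alcohol array C8(OH)–C7–C11(=C13H2) inside the α-methylene-γ-lactone: in the open-chain precursor the lactone already exists as a 3-(bromomethyl)butenolide, whose allylchromium species attacks a tethered enal through C7. One operation forms the ring, sets C7 and C8 from C6, and shifts the double bond into the exocyclic position. The chain comes from (S)-citronellal (C10); C4 is set by Sharpless epoxidation, C5/C6 by Brown alkoxyallylboration, and the C9 ketone travels as a methylidene group.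

Key step: step 12

Remark (numbering): germacrane numbering is used for all intermediates: lactone O–C6, C7 (ring fusion), C11 (=C13H2), C12 (lactone C=O); C8 (CHOH), C9 (C=O), C10 (CH–CH3), C1–C3 (CH2), C4 (C(OH)CH3), C5 (CH–O-isobutyryl). The target is 4R,5S,6R,7S,8S,10S.
Remark (assumption): allyl methoxymethyl ether (6) is taken as a catalogue compound; if it has to be made from allyl alcohol and MOMCl, this adds one step outside the longest linear sequence.

Step 1
Reactants: 1 (S)-citronellal
Product: 2 2-[(2S)-2,6-dimethylhept-5-en-1-yl]-1,3-dioxolane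
Conditions: HOCH2CH2OH, p-TsOH (cat.), benzene, reflux (Dean–Stark)
Reagents that add atoms: ethylene glycol, OCCO
Why: Acid-catalysed acetalisation (1,3-dioxolane formation) masks the future C8 aldehyde against the oxidants, LiAlH4 and the allylborane used later; C10 is the bought stereocentre and, being β to the carbonyl, is not touched.

Step 2
Reactants: 2 2-[(2S)-2,6-dimethylhept-5-en-1-yl]-1,3-dioxolane
Product: 3 (2E,6S)-7-(1,3-dioxolan-2-yl)-2,6-dimethylhept-2-en-1-ol
Conditions: SeO2 (cat.), t-BuOOH, salicylic acid (cat.), CH2Cl2, rt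
Reagents that add atoms: tert-butyl hydroperoxide, CC(C)(C)OO (net oxygen source; the oxygen is relayed by catalytic selenium dioxide, O=[Se]=O)
Why: Selenium dioxide allylic oxidation (ene reaction followed by [2,3]-sigmatropic shift, run catalytically with t-BuOOH) hydroxylates the (E)-methyl group of the trisubstituted alkene selectively to give the (E)-allylic alcohol at C5; no stereocentre is formed.

Step 3
Reactants: 3 (2E,6S)-7-(1,3-dioxolan-2-yl)-2,6-dimethylhept-2-en-1-ol
Product: 4 [(2S,3S)-3-[(3S)-4-(1,3-dioxolan-2-yl)-3-methylbutyl]-2-methyloxiran-2-yl]methanol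
Conditions: Ti(Oi-Pr)4 (cat.), L-(+)-diethyl tartrate (cat.), t-BuOOH, 4 Å MS, CH2Cl2, −20 °C
Reagents that add atoms: tert-butyl hydroperoxide, CC(C)(C)OO
Why: Sharpless asymmetric epoxidation: with L-(+)-tartrate the titanium catalyst delivers oxygen to the alkene face that gives the (2S,3S)-epoxide, which fixes C4 (R in the target) under catalyst control, independent of the remote C10 centre.

Step 4
Reactants: 4 [(2S,3S)-3-[(3S)-4-(1,3-dioxolan-2-yl)-3-methylbutyl]-2-methyloxiran-2-yl]methanol
Product: 5 (2R,3S)-3-[(3S)-4-(1,3-dioxolan-2-yl)-3-methylbutyl]-2-methyloxirane-2-carbaldehyde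
Conditions: TEMPO (cat.), PhI(OAc)2, CH2Cl2, rt
Reagents that add atoms: none
Why: Oxoammonium (TEMPO) oxidation with PhI(OAc)2 as terminal oxidant stops at the aldehyde and leaves the epoxide and the acetal intact; the α-carbon is quaternary, so the epoxy aldehyde cannot epimerise.

Step 5
Reactants: 5 (2R,3S)-3-[(3S)-4-(1,3-dioxolan-2-yl)-3-methylbutyl]-2-methyloxirane-2-carbaldehyde; 6 allyl methoxymethyl ether
Product: 8 (1S,2R)-1-[(2S,3S)-3-[(3S)-4-(1,3-dioxolan-2-yl)-3-methylbutyl]-2-methyloxiran-2-yl]-2-(methoxymethoxy)but-3-en-1-ol, via allylborane 7 (not isolated)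
Conditions: 6, s-BuLi, THF, −78 °C; (−)-Ipc2BOMe [from (+)-α-pinene]; BF3·OEt2; then 5, −78 °C; NaBO3·4H2O, THF–H2O, rt
Reagents that add atoms: none
Why: Brown asymmetric γ-alkoxyallylboration: the (Z)-γ-alkoxyallylborane reacts through a closed chair transition state, so the Z geometry gives the syn C5-OH/C6-OMOM pair, and the isopinocampheyl groups derived from (+)-α-pinene direct attack to the Si face of the aldehyde, which sets C5 (S) and C6 (R) under reagent control (the α-quaternary epoxy aldehyde has only a weak intrinsic bias).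

Step 6
Reactants: 8 (1S,2R)-1-[(2S,3S)-3-[(3S)-4-(1,3-dioxolan-2-yl)-3-methylbutyl]-2-methyloxiran-2-yl]-2-(methoxymethoxy)but-3-en-1-ol
Product: 9 (3R,4S,5R,9S)-10-(1,3-dioxolan-2-yl)-3-(methoxymethoxy)-5,9-dimethyldec-1-ene-4,5-diol
Conditions: LiAlH4, THF, 0 °C → rt
Reagents that add atoms: none
Why: Hydride opening of the trisubstituted epoxide (SN2 reduction with LiAlH4) occurs at the secondary carbon C3, away from the quaternary C4, so the C4–O bond and its configuration are kept and the tertiary C4 alcohol results; acetal, MOM ether and vinyl group are inert.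

Step 7
Reactants: 9 (3R,4S,5R,9S)-10-(1,3-dioxolan-2-yl)-3-(methoxymethoxy)-5,9-dimethyldec-1-ene-4,5-diol; 10 isobutyryl chloride
Product: 11 (3R,4S,5R,9S)-10-(1,3-dioxolan-2-yl)-5-hydroxy-3-(methoxymethoxy)-5,9-dimethyldec-1-en-4-yl 2-methylpropanoate
Conditions: pyridine, DMAP (cat.), CH2Cl2, 0 °C → rt
Reagents that add atoms: none
Why: DMAP-catalysed acylation (esterification with an acid chloride) takes place only at the secondary C5 hydroxyl, the tertiary C4 hydroxyl being too hindered; no stereocentre is affected.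

Step 8
Reactants: 11 (3R,4S,5R,9S)-10-(1,3-dioxolan-2-yl)-5-hydroxy-3-(methoxymethoxy)-5,9-dimethyldec-1-en-4-yl 2-methylpropanoate
Product: 12 (3R,4S,5R,9S)-3,5-dihydroxy-5,9-dimethyl-11-oxoundec-1-en-4-yl 2-methylpropanoate
Conditions: Me2BBr, CH2Cl2, −78 °C; then aq. NaHCO3–THF
Reagents that add atoms: water, O
Why: Bromodimethylborane cleaves the MOM ether and the dioxolane by Lewis-acid-assisted C–O cleavage at low temperature (acetal and MOM ether cleavage), and the α-bromo ethers are hydrolysed on work-up; the cold, non-protic conditions are chosen to keep the isobutyrate on O5 and to leave the tertiary alcohol untouched.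

Step 9
Reactants: 12 (3R,4S,5R,9S)-3,5-dihydroxy-5,9-dimethyl-11-oxoundec-1-en-4-yl 2-methylpropanoate
Product: 13 (3R,4S,5R,9S)-10-formyl-3,5-dihydroxy-5,9-dimethylundeca-1,10-dien-4-yl 2-methylpropanoate
Conditions: aq. CH2O (37%), pyrrolidine (cat.), EtCO2H (cat.), i-PrOH, 45 °C
Reagents that add atoms: formaldehyde, C=O
Why: Organocatalytic α-methylenation (Mannich condensation of the enamine with formaldehyde followed by elimination of the amine) turns C9H2 into the C9 methylidene that masks the future ketone; C10 is not α to the carbonyl and keeps its configuration.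

Step 10
Reactants: 13 (3R,4S,5R,9S)-10-formyl-3,5-dihydroxy-5,9-dimethylundeca-1,10-dien-4-yl 2-methylpropanoate; 14 2-(bromomethyl)acrylic acid
Product: 15 (3R,4S,5R,9S)-10-formyl-5-hydroxy-5,9-dimethyl-4-(2-methylpropanoyloxy)undeca-1,10-dien-3-yl 2-(bromomethyl)prop-2-enoate
Conditions: DCC, DMAP (cat.), CH2Cl2, −20 → 0 °C
Reagents that add atoms: none
Why: Steglich esterification acylates the secondary allylic C6 hydroxyl (the tertiary C4 hydroxyl does not react) and brings in C11, C12 and C13 of the lactone; low temperature and little DMAP protect the allylic bromide.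

Step 11
Reactants: 15 (3R,4S,5R,9S)-10-formyl-5-hydroxy-5,9-dimethyl-4-(2-methylpropanoyloxy)undeca-1,10-dien-3-yl 2-(bromomethyl)prop-2-enoate
Product: 16 (1S,2R,6S)-1-[(2R)-4-(bromomethyl)-5-oxo-2,5-dihydrofuran-2-yl]-7-formyl-2-hydroxy-2,6-dimethyloct-7-en-1-yl 2-methylpropanoate
Conditions: Grubbs II (5 mol%), toluene, 80 °C
Reagents that add atoms: none
Why: Ring-closing metathesis between the C7 vinyl group and the acrylate alkene closes the five-membered butenolide (the lactone ring) with loss of ethylene, in preference to any medium ring; C6 is unchanged and the allylic bromide is tolerated by the ruthenium carbene.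

Step 12
Reactants: 16 (1S,2R,6S)-1-[(2R)-4-(bromomethyl)-5-oxo-2,5-dihydrofuran-2-yl]-7-formyl-2-hydroxy-2,6-dimethyloct-7-en-1-yl 2-methylpropanoate
Product: 18 (3aS,4S,6S,10R,11S,11aR)-4,10-dihydroxy-6,10-dimethyl-3,5-dimethylidene-2-oxoperhydrocyclodeca[b]furan-11-yl 2-methylpropanoate, via allylchromium species 17 (not isolated)
Conditions: CrCl2 (8 equiv), THF, rt, slow addition of 16 (final 2 mM); aq. NH4Cl
Reagents that add atoms: none
Why: CrCl2 reduces the allylic C13–Br bond by two one-electron transfers to the allylchromium(III) species 17, which adds to the C8 aldehyde through its γ-carbon C7 in a closed chair transition state with shift of the double bond to C11=C13; this is an intramolecular Nozaki–Hiyama allylation of the 2-(alkoxycarbonyl)allyl type, whose closest precedents are the intermolecular chromium-mediated additions of 3-(bromomethyl)butenolides and 2-(bromomethyl)acrylates to aldehydes and the Nozaki–Hiyama macrocyclisations of allylic bromides. The ten-membered carbocycle is closed by C7–C8 bond formation as a 10-exo-trig addition to the aldehyde with γ (SE2′) reaction of the allylmetal, under high dilution. C7 is set by the resident C6 stereocentre: the aldehyde is delivered to the butenolide face anti to the C5 substituent, which gives the trans-fused lactone, the fusion in which the seven-atom tether (C5 to C9) joins C6 and C8 with a relaxed anti-type dihedral about C6–C7. C8 is set by the chair transition state, in which the ring-locked allyl unit behaves as an (E)-γ-substituted allylmetal and the aldehyde substituent C9 sits pseudo-equatorially, which gives the anti relationship between C6 and the C8 hydroxyl found in the target. The step needs chemoselectivity for the aldehyde over lactone, ester and free tertiary alcohol and γ- over α-attack; the first follows from the low basicity and aldehyde selectivity of allylchromium reagents, the second from conjugation with the lactone carbonyl, which keeps chromium on C13. Slow addition suppresses oligomerisation.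

Step 13
Reactants: 18 (3aS,4S,6S,10R,11S,11aR)-4,10-dihydroxy-6,10-dimethyl-3,5-dimethylidene-2-oxoperhydrocyclodeca[b]furan-11-yl 2-methylpropanoate
Product: 19 (3aS,4S,6S,10R,11S,11aR)-4,10-dihydroxy-6,10-dimethyl-3-methylidene-2,5-dioxoperhydrocyclodeca[b]furan-11-yl 2-methylpropanoate (CNP0270933.1)
Conditions: O3, CH2Cl2–MeOH, Sudan Red 7B (indicator), −78 °C; then Me2S, −78 °C → rt
Reagents that add atoms: ozone, [O-][O+]=O
Why: Ozonolysis (Criegee mechanism, reductive work-up) cleaves the electron-richer, non-conjugated C9 methylidene in preference to the electron-poor α-methylene lactone, the end point being shown by the indicator dye, and unveils the C9 ketone; the neutral work-up leaves C8 and C10 unchanged.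

Compound list
1 | (S)-citronellal, (3S)-3,7-dimethyloct-6-enal | O=CC[C@@H](C)CCC=C(C)C | starting material
2 | 2-[(2S)-2,6-dimethylhept-5-en-1-yl]-1,3-dioxolane | C1COC(O1)C[C@@H](C)CCC=C(C)C | intermediate
3 | (2E,6S)-7-(1,3-dioxolan-2-yl)-2,6-dimethylhept-2-en-1-ol | C1COC(O1)C[C@@H](C)CC/C=C(\C)CO | intermediate
4 | [(2S,3S)-3-[(3S)-4-(1,3-dioxolan-2-yl)-3-methylbutyl]-2-methyloxiran-2-yl]methanol | C1COC(O1)C[C@@H](C)CC[C@@H]1O[C@@]1(C)CO | intermediate
5 | (2R,3S)-3-[(3S)-4-(1,3-dioxolan-2-yl)-3-methylbutyl]-2-methyloxirane-2-carbaldehyde | C1COC(O1)C[C@@H](C)CC[C@@H]1O[C@@]1(C)C=O | intermediate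
6 | allyl methoxymethyl ether, 3-(methoxymethoxy)prop-1-ene | C=CCOCOC | starting material
7 | [(Z)-3-(methoxymethoxy)prop-2-en-1-yl]bis(isopinocampheyl)borane (Ipc groups from (+)-α-pinene) | COCO/C=C\CB([C@@H]1C[C@@H]2C[C@@H](C2(C)C)[C@H]1C)[C@@H]1C[C@@H]2C[C@@H](C2(C)C)[C@H]1C | intermediate
8 | (1S,2R)-1-[(2S,3S)-3-[(3S)-4-(1,3-dioxolan-2-yl)-3-methylbutyl]-2-methyloxiran-2-yl]-2-(methoxymethoxy)but-3-en-1-ol | C1COC(O1)C[C@@H](C)CC[C@@H]1O[C@@]1(C)[C@@H](O)[C@H](OCOC)C=C | intermediate
9 | (3R,4S,5R,9S)-10-(1,3-dioxolan-2-yl)-3-(methoxymethoxy)-5,9-dimethyldec-1-ene-4,5-diol | C1COC(O1)C[C@@H](C)CCC[C@@](C)(O)[C@@H](O)[C@H](OCOC)C=C | intermediate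
10 | isobutyryl chloride, 2-methylpropanoyl chloride | CC(C)C(=O)Cl | starting material
11 | (3R,4S,5R,9S)-10-(1,3-dioxolan-2-yl)-5-hydroxy-3-(methoxymethoxy)-5,9-dimethyldec-1-en-4-yl 2-methylpropanoate | C1COC(O1)C[C@@H](C)CCC[C@@](C)(O)[C@@H](OC(=O)C(C)C)[C@H](OCOC)C=C | intermediate
12 | (3R,4S,5R,9S)-3,5-dihydroxy-5,9-dimethyl-11-oxoundec-1-en-4-yl 2-methylpropanoate | O=CC[C@@H](C)CCC[C@@](C)(O)[C@@H](OC(=O)C(C)C)[C@H](O)C=C | intermediate
13 | (3R,4S,5R,9S)-10-formyl-3,5-dihydroxy-5,9-dimethylundeca-1,10-dien-4-yl 2-methylpropanoate | O=CC(=C)[C@@H](C)CCC[C@@](C)(O)[C@@H](OC(=O)C(C)C)[C@H](O)C=C | intermediate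
14 | 2-(bromomethyl)acrylic acid, 2-(bromomethyl)prop-2-enoic acid | C=C(CBr)C(=O)O | starting material
15 | (3R,4S,5R,9S)-10-formyl-5-hydroxy-5,9-dimethyl-4-(2-methylpropanoyloxy)undeca-1,10-dien-3-yl 2-(bromomethyl)prop-2-enoate | O=CC(=C)[C@@H](C)CCC[C@@](C)(O)[C@@H](OC(=O)C(C)C)[C@H](OC(=O)C(=C)CBr)C=C | intermediate
16 | (1S,2R,6S)-1-[(2R)-4-(bromomethyl)-5-oxo-2,5-dihydrofuran-2-yl]-7-formyl-2-hydroxy-2,6-dimethyloct-7-en-1-yl 2-methylpropanoate | O=CC(=C)[C@@H](C)CCC[C@@](C)(O)[C@@H](OC(=O)C(C)C)[C@@H]1OC(=O)C(CBr)=C1 | intermediate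
17 | dichloro(allyl)chromium(III) species of 16 (CrCl2 on C13 in place of Br; THF ligands omitted) | O=CC(=C)[C@@H](C)CCC[C@@](C)(O)[C@@H](OC(=O)C(C)C)[C@@H]1OC(=O)C(C[Cr](Cl)Cl)=C1 | intermediate
18 | (3aS,4S,6S,10R,11S,11aR)-4,10-dihydroxy-6,10-dimethyl-3,5-dimethylidene-2-oxoperhydrocyclodeca[b]furan-11-yl 2-methylpropanoate (the 9-methylidene analogue of the target) | C=C1C(=O)O[C@@H]2[C@@H]1[C@H](O)C(=C)[C@@H](C)CCC[C@@](C)(O)[C@H]2OC(=O)C(C)C | intermediate
19 | (3aS,4S,6S,10R,11S,11aR)-4,10-dihydroxy-6,10-dimethyl-3-methylidene-2,5-dioxoperhydrocyclodeca[b]furan-11-yl 2-methylpropanoate (CNP0270933.1) | C=C1C(=O)O[C@@H]2[C@@H]1[C@H](O)C(=O)[C@@H](C)CCC[C@@](C)(O)[C@H]2OC(=O)C(C)C | target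

Total step count: 13
Longest linear sequence: 13 steps (1 → 19)

Steps most likely to fail

Step 12 (key macrocyclisation). The closure of the medium ring may lose against oligomerisation, the allylchromium species may be protonated or may eliminate the C6 carboxylate before it reaches the aldehyde, the C8 chromium alkoxide may translactonise onto C12, or the aldehyde may be taken from the wrong face at C7 or C8. The fallback sets out from 16 and comes back at 18, and replaces the reductive metalation by an allylboration. Palladium-catalysed borylation of the allylic bromide (B2pin2, Pd2(dba)3 cat., THF–DMSO, rt) should give the isolable (1S,2R,6S)-7-formyl-2-hydroxy-2,6-dimethyl-1-[(2R)-5-oxo-4-[(4,4,5,5-tetramethyl-1,3,2-dioxaborolan-2-yl)methyl]-2,5-dihydrofuran-2-yl]oct-7-en-1-yl 2-methylpropanoate F1. This non-basic allyl donor is then cyclised under high dilution with Lewis-acid catalysis (Sc(OTf)3 cat., toluene, −20 °C → rt) through the same closed chair transition state, and aqueous work-up of the borate should give 18.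

Step 13 (ozonolysis). The two 1,1-disubstituted alkenes may not be told apart well enough, so that the α-methylene lactone is cleaved as well, or the allylic alcohol may suffer anomalous cleavage of the C8–C9 bond. The fallback sets out from 18 and comes back at 19, and takes the lactone alkene out of play. Dimethylamine (THF, rt) adds to the α-methylene lactone to give the 13-(dimethylamino)-11,13-dihydro derivative of 18 F2. Ozonolysis of its trifluoroacetate salt (TFA, O3, CH2Cl2–MeOH, −78 °C; Me2S) gives the 13-(dimethylamino)-11,13-dihydro derivative of 19 F3. Quaternisation (MeI, CH2Cl2) gives the trimethylammonium iodide of F3 F4, and elimination with aq. NaHCO3 restores the methylidene group and gives 19.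

Step 5 (alkoxyallylboration of the epoxy aldehyde). The trisubstituted epoxide next to the aldehyde may open or rearrange in the Lewis-acidic reagent mixture, and facial control may erode if the epoxy aldehyde opposes the reagent. The fallback sets out from 4 and comes back at 9, and opens the epoxide first. LiAlH4 (THF, 0 °C) reduces 4 to (2R,6S)-7-(1,3-dioxolan-2-yl)-2,6-dimethylheptane-1,2-diol F5. Silylation (TESCl, imidazole, DMAP, DMF, 40 °C) gives 2-[(2S,6R)-2,6-dimethyl-6,7-bis(triethylsilyloxy)heptyl]-1,3-dioxolane F6. Swern oxidation, which converts a primary triethylsilyl ether directly into the aldehyde, gives (2R,6S)-7-(1,3-dioxolan-2-yl)-2,6-dimethyl-2-(triethylsilyloxy)heptanal F7. Alkoxyallylboration with borane 7, now with Felkin and reagent control matched, gives (3R,4S,5R,9S)-10-(1,3-dioxolan-2-yl)-3-(methoxymethoxy)-5,9-dimethyl-5-(triethylsilyloxy)dec-1-en-4-ol F8, and TBAF (THF, 0 °C) gives 9.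

Further compounds
F1 | step 12 | (1S,2R,6S)-7-formyl-2-hydroxy-2,6-dimethyl-1-[(2R)-5-oxo-4-[(4,4,5,5-tetramethyl-1,3,2-dioxaborolan-2-yl)methyl]-2,5-dihydrofuran-2-yl]oct-7-en-1-yl 2-methylpropanoate | O=CC(=C)[C@@H](C)CCC[C@@](C)(O)[C@@H](OC(=O)C(C)C)[C@@H]1OC(=O)C(CB2OC(C)(C)C(C)(C)O2)=C1
F2 | step 13 | 13-(dimethylamino)-11,13-dihydro derivative of 18 (configuration at C11 not assigned) | CN(C)CC1C(=O)O[C@@H]2[C@@H]1[C@H](O)C(=C)[C@@H](C)CCC[C@@](C)(O)[C@H]2OC(=O)C(C)C
F3 | step 13 | 13-(dimethylamino)-11,13-dihydro derivative of 19 (configuration at C11 not assigned) | CN(C)CC1C(=O)O[C@@H]2[C@@H]1[C@H](O)C(=O)[C@@H](C)CCC[C@@](C)(O)[C@H]2OC(=O)C(C)C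
F4 | step 13 | trimethylammonium iodide of F3 (configuration at C11 not assigned) | C[N+](C)(C)CC1C(=O)O[C@@H]2[C@@H]1[C@H](O)C(=O)[C@@H](C)CCC[C@@](C)(O)[C@H]2OC(=O)C(C)C.[I-]
F5 | step 5 | (2R,6S)-7-(1,3-dioxolan-2-yl)-2,6-dimethylheptane-1,2-diol | C1COC(O1)C[C@@H](C)CCC[C@@](C)(O)CO
F6 | step 5 | 2-[(2S,6R)-2,6-dimethyl-6,7-bis(triethylsilyloxy)heptyl]-1,3-dioxolane | C1COC(O1)C[C@@H](C)CCC[C@@](C)(O[Si](CC)(CC)CC)CO[Si](CC)(CC)CC
F7 | step 5 | (2R,6S)-7-(1,3-dioxolan-2-yl)-2,6-dimethyl-2-(triethylsilyloxy)heptanal | C1COC(O1)C[C@@H](C)CCC[C@@](C)(O[Si](CC)(CC)CC)C=O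
F8 | step 5 | (3R,4S,5R,9S)-10-(1,3-dioxolan-2-yl)-3-(methoxymethoxy)-5,9-dimethyl-5-(triethylsilyloxy)dec-1-en-4-ol | C1COC(O1)C[C@@H](C)CCC[C@@](C)(O[Si](CC)(CC)CC)[C@@H](O)[C@H](OCOC)C=C
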